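**Retrosynthetic overview**
- All strategic disconnections are carbon–oxygen bonds: the hemiacetal C–OH (the only stereocentre, made last), the diaryl ether C–O (closes the seven-membered ring) and the depside ester C–O.
- Ring A (the methoxy ring) comes from everninic acid, made from orcylaldehyde. Its CH2OH is added after esterification by phenol-directed ortho-hydroxymethylation.
- Ring B (the phthalide ring) comes from 2,4-dimethoxy-3-methylbenzaldehyde by oxidation, carboxylate-directed ortho-lithiation/formylation, bromination and demethylation, and is carried as a racemic methyl pseudoester.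
- Ring order: phthalide lactone first, then the dioxepinone ring by intramolecular Ullmann etherification, then an enantioconvergent hydrolysis of a bromo-acylal sets the (R)-hemiacetal.

Assumption: the hemiacetal carbon is (R) by CIP and is labile to ring–chain tautomerism in basic or protic media, so it is set in the last step under kinetic control and the product is isolated cold by direct crystallisation; compounds 7–15 are racemic at that carbon, which is of no consequence.

**Step 1**
Reactants: 1 2,4-dihydroxy-6-methylbenzaldehyde (orcylaldehyde)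
Product: 2 2-hydroxy-4-methoxy-6-methylbenzaldehyde
Conditions: MeI (1.05 equiv), K2CO3, acetone, rt
Reagents that add atoms: iodomethane, CI
Why: Williamson O-methylation is selective for the 4-OH because the 2-OH is hydrogen-bonded to the aldehyde and far less nucleophilic.

**Step 2**
Reactants: 2 2-hydroxy-4-methoxy-6-methylbenzaldehyde
Product: 3 2-hydroxy-4-methoxy-6-methylbenzoic acid (everninic acid)
Conditions: NaClO2, NaH2PO4, 2-methyl-2-butene (20 equiv), t-BuOH/H2O, 0 °C to rt
Reagents that add atoms: sodium chlorite, [Na+].[O-]Cl=O
Why: Pinnick oxidation converts the aryl aldehyde to the acid without touching the phenol, the excess alkene trapping HOCl before it can chlorinate the electron-rich ring.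

**Step 3**
Reactants: 4 2,4-dimethoxy-3-methylbenzaldehyde
Product: 5 2,4-dimethoxy-3-methylbenzoic acid
Conditions: NaClO2, NaH2PO4, 2-methyl-2-butene, t-BuOH/H2O, rt
Reagents that add atoms: sodium chlorite, [Na+].[O-]Cl=O
Why: Pinnick oxidation of an unhindered, non-enolisable aryl aldehyde is reliable.

**Step 4**
Reactants: 5 2,4-dimethoxy-3-methylbenzoic acid
Product: 7 racemic 3-hydroxy-5,7-dimethoxy-6-methylisobenzofuran-1(3H)-one, via lithium 6-lithio-2,4-dimethoxy-3-methylbenzoate 6 (not isolated)
Conditions: s-BuLi (2.2 equiv), TMEDA, THF, −78 °C; DMF; 2 M HCl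
Reagents that add atoms: N,N-dimethylformamide, CN(C)C=O (sec-butyllithium, CCC(C)[Li], puts lithium only into intermediate 6)
Why: Carboxylate-directed ortho-metalation lithiates C6, the only position ortho to the carboxylate (C2 carries OMe, C3 carries the methyl), and formylation gives the 6-formyl acid, which exists as its ring tautomer 7, a racemic hydroxyphthalide.

**Step 5**
Reactants: 7 racemic 3-hydroxy-5,7-dimethoxy-6-methylisobenzofuran-1(3H)-one
Product: 8 racemic 4-bromo-3-hydroxy-5,7-dimethoxy-6-methylisobenzofuran-1(3H)-one
Conditions: NBS (1.05 equiv), MeCN, 0 °C to rt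
Reagents that add atoms: N-bromosuccinimide, O=C1CCC(=O)N1Br
Why: Electrophilic aromatic bromination can only occur at C4, the single free ring position, which is activated ortho and para by the two methoxy groups.

**Step 6**
Reactants: 8 racemic 4-bromo-3-hydroxy-5,7-dimethoxy-6-methylisobenzofuran-1(3H)-one
Product: 10 racemic 4-bromo-5,7-dihydroxy-3-methoxy-6-methylisobenzofuran-1(3H)-one, via 4-bromo-3,5,7-trihydroxy-6-methylisobenzofuran-1(3H)-one 9 (not isolated)
Conditions: BBr3 (5 equiv), CH2Cl2, −78 °C to rt; then MeOH, reflux
Reagents that add atoms: methanol, CO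
Why: BBr3 ether cleavage frees both phenols, and the HBr/MeOH quench turns the hydroxyphthalide into its methyl pseudoester by acid-catalysed (Fischer-type) acetalisation, masking the hemiacetal for the coupling steps.

**Step 7**
Reactants: 3 2-hydroxy-4-methoxy-6-methylbenzoic acid (everninic acid); 10 racemic 4-bromo-5,7-dihydroxy-3-methoxy-6-methylisobenzofuran-1(3H)-one
Product: 11 racemic 4-bromo-7-hydroxy-3-methoxy-6-methyl-1-oxo-1,3-dihydroisobenzofuran-5-yl 2-hydroxy-4-methoxy-6-methylbenzoate (depside)
Conditions: (CF3CO)2O (3 equiv), toluene, 0 °C to rt; then MeOH, rt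
Reagents that add atoms: none
Why: Trifluoroacetic anhydride-mediated depside esterification acylates the 5-OH (para to the lactone carbonyl, not chelated) in preference to the chelated 7-OH and tolerates the hydrogen-bonded 2-OH of the acid; the methanol quench removes trifluoroacetates and restores any exchanged pseudoester.

**Step 8**
Reactants: 11 depside
Product: 13 racemic 4-bromo-7-hydroxy-3-methoxy-6-methyl-1-oxo-1,3-dihydroisobenzofuran-5-yl 2-hydroxy-3-(hydroxymethyl)-4-methoxy-6-methylbenzoate, via benzodioxaborinine depside 12 (not isolated)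
Conditions: PhB(OH)2 (1.5 equiv), (CH2O)n, EtCO2H (cat.), toluene, reflux (Dean–Stark); then pinacol, THF, 40 °C
Reagents that add atoms: formaldehyde (as paraformaldehyde), C=O (phenylboronic acid, OB(O)c1ccccc1, is carried only by intermediate 12)
Why: Nagata boron-templated ortho-hydroxymethylation delivers formaldehyde only ortho to a phenol, and ring A C3 is the only free ortho position in the molecule (the ring B phenol has none); the cyclic phenylboronate protects the saligenin until pinacol transesterification releases it.

**Step 9**
Reactants: 13 hydroxymethyl depside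
Product: 14 racemic cryptostictic acid methyl pseudoester (the target skeleton with OMe in place of the hemiacetal OH)
Conditions: CuI (20 mol%), N,N-dimethylglycine·HCl (60 mol%), Cs2CO3 (3.5 equiv), 4 Å MS, 1,4-dioxane (0.01 M), 90 °C; 1 M HCl work-up
Reagents that add atoms: none
Why: Intramolecular Ullmann diaryl ether synthesis with monovalent copper closes the seven-membered dioxepinone ring from the ring A phenoxide onto the ring B C4–Br, the tether overcoming the steric demand of a tetra-ortho-substituted ether.

**Step 10**
Reactants: 14 racemic cryptostictic acid methyl pseudoester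
Product: 16 (R)-cryptostictic acid, via bis-bromide 15 (not isolated)
Conditions: TMSBr (6 equiv), CH2Cl2, 0 °C to rt, evaporate; then chiral squaramide (10 mol%), H2O (6 equiv), 2,2-dimethyloxirane (5 equiv), toluene/CH2Cl2 4:1, −40 °C; cold heptane, filter
Reagents that add atoms: water, O (bromotrimethylsilane, C[Si](C)(C)Br, puts bromine only into intermediate 15)
Why: Proposed new method: an enantioconvergent hydrolysis of a racemic bromo-acylal — TMSBr first converts both the pseudoester OMe and the ring A CH2OH into bromides, so no free alcohol accompanies the electrophile; the squaramide hydrogen-bond donor (3,5-bis(trifluoromethyl)anilino squaramide of a tert-leucine 2-(9-phenanthryl)pyrrolidine amide) then abstracts bromide from either enantiomer of 15 to give one planar phthalidyl oxocarbenium ion paired with catalyst-bound bromide, and water, hydrogen-bonded to the catalyst amide, attacks one face to form the C–OH bond and set the (R) centre; the epoxide traps HBr irreversibly, so the step is under kinetic control and no acid or base remains to open the hemiacetal, while the achiral ring A benzylic bromide is hydrolysed by the same anion-abstraction pathway; the closest known reaction type is chiral hydrogen-bond-donor anion-abstraction catalysis of 1-chloroisochromans, glycosyl chlorides and benzhydryl bromides with epoxide acid scavengers, together with the classical racemic hydrolysis of 3-bromophthalides, and the catalyst enantiomer that gives (R) has to be chosen by running both antipodes.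

**Compound list**
1 | 2,4-dihydroxy-6-methylbenzaldehyde (orcylaldehyde) | Cc1cc(O)cc(O)c1C=O | starting material
2 | 2-hydroxy-4-methoxy-6-methylbenzaldehyde | COc1cc(C)c(C=O)c(O)c1 | intermediate
3 | 2-hydroxy-4-methoxy-6-methylbenzoic acid (everninic acid) | COc1cc(C)c(C(=O)O)c(O)c1 | intermediate
4 | 2,4-dimethoxy-3-methylbenzaldehyde | COc1ccc(C=O)c(OC)c1C | starting material
5 | 2,4-dimethoxy-3-methylbenzoic acid | COc1ccc(C(=O)O)c(OC)c1C | intermediate
6 | lithium 6-lithio-2,4-dimethoxy-3-methylbenzoate | COc1cc([Li])c(C(=O)[O-])c(OC)c1C.[Li+] | intermediate (not isolated)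
7 | racemic 3-hydroxy-5,7-dimethoxy-6-methylisobenzofuran-1(3H)-one | COc1cc2C(O)OC(=O)c2c(OC)c1C | intermediate
8 | racemic 4-bromo-3-hydroxy-5,7-dimethoxy-6-methylisobenzofuran-1(3H)-one | COc1c(Br)c2C(O)OC(=O)c2c(OC)c1C | intermediate
9 | racemic 4-bromo-3,5,7-trihydroxy-6-methylisobenzofuran-1(3H)-one | Cc1c(O)c(Br)c2C(O)OC(=O)c2c1O | intermediate (not isolated)
10 | racemic 4-bromo-5,7-dihydroxy-3-methoxy-6-methylisobenzofuran-1(3H)-one | COC1OC(=O)c2c(O)c(C)c(O)c(Br)c12 | intermediate
11 | racemic 4-bromo-7-hydroxy-3-methoxy-6-methyl-1-oxo-1,3-dihydroisobenzofuran-5-yl 2-hydroxy-4-methoxy-6-methylbenzoate | COc1cc(C)c(C(=O)Oc2c(C)c(O)c3C(=O)OC(OC)c3c2Br)c(O)c1 | intermediate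
12 | racemic 4-bromo-7-hydroxy-3-methoxy-6-methyl-1-oxo-1,3-dihydroisobenzofuran-5-yl 5-methoxy-7-methyl-2-phenyl-4H-benzo[d][1,3,2]dioxaborinine-8-carboxylate | COc1cc(C)c(C(=O)Oc2c(C)c(O)c3C(=O)OC(OC)c3c2Br)c4OB(c5ccccc5)OCc14 | intermediate (not isolated)
13 | racemic 4-bromo-7-hydroxy-3-methoxy-6-methyl-1-oxo-1,3-dihydroisobenzofuran-5-yl 2-hydroxy-3-(hydroxymethyl)-4-methoxy-6-methylbenzoate | COc1cc(C)c(C(=O)Oc2c(C)c(O)c3C(=O)OC(OC)c3c2Br)c(O)c1CO | intermediate
14 | racemic cryptostictic acid methyl pseudoester (depsidone; OMe on the acylal carbon) | COc1cc(C)c2c(c1CO)Oc1c(c(C)c(O)c3c1C(OC)OC3=O)OC2=O | intermediate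
15 | racemic bis-bromide (depsidone with CH2Br on ring A and Br on the acylal carbon) | COc1cc(C)c2c(c1CBr)Oc1c(c(C)c(O)c3c1C(Br)OC3=O)OC2=O | intermediate (not isolated)
16 | (R)-cryptostictic acid | COc1cc(C)c2c(c1CO)Oc1c(c(C)c(O)c3c1[C@H](O)OC3=O)OC2=O | target

**Step count and risks**
Total steps: 10. Longest linear sequence: 8 (steps 3 to 10, from compound 4).

Step 10 is the most likely to fail. The reaction is unprecedented, the sense and level of induction are unknown, the ring A benzylic bromide may hydrolyse slowly at −40 °C, and the product can racemise if it stays in solution. The fallback sets out from 14 and comes back at 16: hydrolysis of the pseudoester with 2 M HCl in 1,4-dioxane at 50 °C gives racemic cryptostictic acid F1, which is resolved by preparative chiral SFC (immobilised amylose phase, CO2/MeCN with 0.1% formic acid, column at 5 °C) to give 16; the unwanted enantiomer is re-equilibrated with catalytic iPr2NEt in THF and recycled.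

Step 9 is the second risk. The aryl bromide is hindered and made electron-rich by the para phenoxide, and the aryl ester may not survive Cs2CO3 at 90 °C. The fallback sets out from 13 and comes back at 14: Miyaura borylation (Pd(dppf)Cl2, B2pin2, KOAc, dioxane, 80 °C) gives the pinacol boronate depside F2, and an intramolecular Chan–Lam etherification with divalent copper (Cu(OAc)2, pyridine, 4 Å MS, O2, CH2Cl2, rt) closes the ring at room temperature to give 14.

Step 8 is the third risk. The Nagata reaction is run on an advanced, chelated salicylate at reflux. The fallback sets out from 2 and comes back at 13, installing the CH2OH before esterification: Nagata hydroxymethylation of 2 gives the benzodioxaborinine aldehyde F3; pinacol exchange releases the saligenin aldehyde F4; 2,2-dimethoxypropane with PPTS gives the acetonide aldehyde F5; Pinnick oxidation gives the acetonide acid F6; DCC/DMAP esterification with 10 gives the acetonide depside F7; and CSA in MeOH removes the acetonide to give 13.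

**Further compounds**
F1 | step 10 | racemic cryptostictic acid | COc1cc(C)c2c(c1CO)Oc1c(c(C)c(O)c3c1C(O)OC3=O)OC2=O
F2 | step 9 | racemic 7-hydroxy-3-methoxy-6-methyl-1-oxo-4-(4,4,5,5-tetramethyl-1,3,2-dioxaborolan-2-yl)-1,3-dihydroisobenzofuran-5-yl 2-hydroxy-3-(hydroxymethyl)-4-methoxy-6-methylbenzoate | COc1cc(C)c(C(=O)Oc2c(C)c(O)c3C(=O)OC(OC)c3c2B4OC(C)(C)C(C)(C)O4)c(O)c1CO
F3 | step 8 | 5-methoxy-7-methyl-2-phenyl-4H-benzo[d][1,3,2]dioxaborinine-8-carbaldehyde | COc1cc(C)c(C=O)c2OB(c3ccccc3)OCc12
F4 | step 8 | 2-hydroxy-3-(hydroxymethyl)-4-methoxy-6-methylbenzaldehyde | COc1cc(C)c(C=O)c(O)c1CO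
F5 | step 8 | 5-methoxy-2,2,7-trimethyl-4H-benzo[d][1,3]dioxine-8-carbaldehyde | COc1cc(C)c(C=O)c2OC(C)(C)OCc12
F6 | step 8 | 5-methoxy-2,2,7-trimethyl-4H-benzo[d][1,3]dioxine-8-carboxylic acid | COc1cc(C)c(C(=O)O)c2OC(C)(C)OCc12
F7 | step 8 | racemic 4-bromo-7-hydroxy-3-methoxy-6-methyl-1-oxo-1,3-dihydroisobenzofuran-5-yl 5-methoxy-2,2,7-trimethyl-4H-benzo[d][1,3]dioxine-8-carboxylate | COc1cc(C)c(C(=O)Oc2c(C)c(O)c3C(=O)OC(OC)c3c2Br)c4OC(C)(C)OCc14
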